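**Retrosynthetic overview**
- The target (halocynthiaxanthin 3'-acetate) is cut at C9=C10: an intermolecular aldol addition of a C13 epoxy ethyl ketone (fragment A) to a C27 acetylenic polyenal (fragment B), then dehydration and removal of one silyl group.
- Fragment A comes from an epoxy aldehyde by Wittig olefination and hydroboration–oxidation; the epoxy aldehyde comes from Sharpless epoxidation of an allylic alcohol made by carbonylation of a vinyl triflate.
- Fragment B comes from two Horner–Wadsworth–Emmons reactions (C15 enynyl phosphonate + C12 aldehyde ester from the C10 dialdehyde), redox adjustment and silyl-to-acetyl exchange; the C15 unit comes from Sonogashira coupling of the same vinyl triflate.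
- The vinyl triflate comes from ketoisophorone by asymmetric transfer hydrogenation, hydrogenation, silylation and triflation.
- Rings: both carbocycles are bought with ketoisophorone; the only ring made is the oxirane (step 7), set anti to the C3 oxygen by reagent control.

Assumption: carotenoid numbering (primed for the acetylenic half) is used in the text, and the hydrogenation product of step 2 is carried on as its C6 epimer mixture because that centre becomes sp2 in step 4.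

**Route**

Step 1
Reactants: 1 2,6,6-trimethylcyclohex-2-ene-1,4-dione (ketoisophorone)
Product: 2 (4S)-4-hydroxy-2,6,6-trimethylcyclohex-2-en-1-one
Conditions: RuCl[(S,S)-TsDPEN](p-cymene) (1 mol%), HCO2H/Et3N 5:2, CH2Cl2, 25 °C
Reagents that add atoms: none
Why: Noyori-type asymmetric transfer hydrogenation reduces only the unhindered C4 carbonyl, and with the alkene in the role of the aryl group of aryl ketones the (S,S)-catalyst gives the (4S)-carbinol that becomes C3 and C3' of the target.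

Step 2
Reactants: 2 (4S)-4-hydroxy-2,6,6-trimethylcyclohex-2-en-1-one
Product: 3 (4R)-4-hydroxy-2,2,6-trimethylcyclohexan-1-one (C6 epimer mixture)
Conditions: H2 (1 atm), 10% Pd/C, EtOAc, 25 °C
Reagents that add atoms: none
Why: Catalytic hydrogenation saturates the conjugated C=C without touching the carbinol centre (the descriptor changes from S to R only because ring priorities change), and the new methyl-bearing centre is flattened again in step 4.

Step 3
Reactants: 3 (4R)-4-hydroxy-2,2,6-trimethylcyclohexan-1-one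
Product: 4 (4R)-2,2,6-trimethyl-4-(triethylsilyloxy)cyclohexan-1-one
Conditions: Et3SiCl, imidazole, DMF, 0 °C to 25 °C
Reagents that add atoms: chlorotriethylsilane, CC[Si](Cl)(CC)CC
Why: Silyl ether formation masks the hydroxyl for the base and hydride steps, and TES is chosen because it leaves at the end under nearly neutral fluoride conditions.

Step 4
Reactants: 4 (4R)-2,2,6-trimethyl-4-(triethylsilyloxy)cyclohexan-1-one
Product: 6 (4R)-2,6,6-trimethyl-4-(triethylsilyloxy)cyclohex-1-en-1-yl trifluoromethanesulfonate, via lithium enolate 5 (not isolated)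
Conditions: lithium diisopropylamide (LDA), THF, −78 to 0 °C; then PhNTf2, −78 to 25 °C
Reagents that add atoms: N-phenylbis(trifluoromethanesulfonimide), O=S(=O)(N(c1ccccc1)S(=O)(=O)C(F)(F)F)C(F)(F)F
Why: Only one α-carbon carries hydrogen, so enolate formation is regiospecific and O-sulfonylation (enol triflate formation) gives the tetrasubstituted vinyl triflate used for both halves.

Step 5
Reactants: 6 (4R)-2,6,6-trimethyl-4-(triethylsilyloxy)cyclohex-1-en-1-yl trifluoromethanesulfonate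
Product: 7 methyl (4R)-2,6,6-trimethyl-4-(triethylsilyloxy)cyclohex-1-ene-1-carboxylate
Conditions: Pd(OAc)2 (5 mol%), PPh3, CO (1 atm), MeOH, Et3N, DMF, 60 °C
Reagents that add atoms: carbon monoxide, [C-]#[O+]; methanol, CO
Why: Palladium-catalysed alkoxycarbonylation (oxidative addition of the vinyl triflate to zerovalent palladium, CO insertion, methanolysis) installs C7.

Step 6
Reactants: 7 methyl (4R)-2,6,6-trimethyl-4-(triethylsilyloxy)cyclohex-1-ene-1-carboxylate
Product: 8 [(4R)-2,6,6-trimethyl-4-(triethylsilyloxy)cyclohex-1-en-1-yl]methanol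
Conditions: i-Bu2AlH (DIBAL-H), CH2Cl2, −78 to 0 °C
Reagents that add atoms: none
Why: DIBAL-H reduction of the conjugated ester gives the primary allylic alcohol needed for directed epoxidation.

Step 7
Reactants: 8 [(4R)-2,6,6-trimethyl-4-(triethylsilyloxy)cyclohex-1-en-1-yl]methanol
Product: 9 [(1R,4S,6R)-2,2,6-trimethyl-4-(triethylsilyloxy)-7-oxabicyclo[4.1.0]heptan-1-yl]methanol
Conditions: Ti(OiPr)4 (20 mol%), D-(−)-diethyl tartrate (25 mol%), t-BuOOH, 4 Å sieves, CH2Cl2, −20 °C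
Reagents that add atoms: tert-butyl hydroperoxide, CC(C)(C)OO
Why: Sharpless asymmetric epoxidation with the unnatural tartrate delivers oxygen to the face of C5=C6 anti to the C3 silyloxy group under reagent control, setting both oxirane carbons as in the target.

Step 8
Reactants: 9 [(1R,4S,6R)-2,2,6-trimethyl-4-(triethylsilyloxy)-7-oxabicyclo[4.1.0]heptan-1-yl]methanol
Product: 10 (1S,4S,6R)-2,2,6-trimethyl-4-(triethylsilyloxy)-7-oxabicyclo[4.1.0]heptane-1-carbaldehyde
Conditions: Dess–Martin periodinane, pyridine, CH2Cl2, 0 to 25 °C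
Reagents that add atoms: none
Why: Dess–Martin oxidation gives the non-enolisable epoxy aldehyde under buffered conditions that spare the oxirane and the TES ether.

Step 9
Reactants: 10 (1S,4S,6R)-2,2,6-trimethyl-4-(triethylsilyloxy)-7-oxabicyclo[4.1.0]heptane-1-carbaldehyde; 11 propyltriphenylphosphonium bromide
Product: 13 triethyl{[(1S,4S,6R)-1-[(1Z)-but-1-en-1-yl]-2,2,6-trimethyl-7-oxabicyclo[4.1.0]heptan-4-yl]oxy}silane, via propylidene ylide 12 (not isolated)
Conditions: NaN(SiMe3)2, THF, 0 °C; then 10, −78 to 25 °C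
Reagents that add atoms: none
Why: Wittig olefination with a non-stabilised ylide adds C8, C9 and C19 and gives mainly the Z-alkene, whose geometry is irrelevant.

Step 10
Reactants: 13 triethyl{[(1S,4S,6R)-1-[(1Z)-but-1-en-1-yl]-2,2,6-trimethyl-7-oxabicyclo[4.1.0]heptan-4-yl]oxy}silane
Product: 15 1-[(1S,4S,6R)-2,2,6-trimethyl-4-(triethylsilyloxy)-7-oxabicyclo[4.1.0]heptan-1-yl]butan-2-ol (carbinol epimer mixture), via B-alkyl-9-BBN 14 (not isolated)
Conditions: 9-BBN, THF, 0 to 60 °C; then 3 M NaOH, 30% H2O2, 0 to 25 °C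
Reagents that add atoms: hydrogen peroxide, OO
Why: Hydroboration–oxidation with bulky 9-BBN puts boron on C8, the alkene carbon remote from the fully substituted oxirane carbon, and the hindered oxirane is not attacked; the carbinol mixture is oxidised next.

Step 11
Reactants: 15 1-[(1S,4S,6R)-2,2,6-trimethyl-4-(triethylsilyloxy)-7-oxabicyclo[4.1.0]heptan-1-yl]butan-2-ol
Product: 16 1-[(1S,4S,6R)-2,2,6-trimethyl-4-(triethylsilyloxy)-7-oxabicyclo[4.1.0]heptan-1-yl]butan-2-one
Conditions: Dess–Martin periodinane, pyridine, CH2Cl2, 0 to 25 °C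
Reagents that add atoms: none
Why: Dess–Martin oxidation gives the ethyl ketone (fragment A) without base, so the base-labile β,γ-epoxy ketone is not enolised.

Step 12
Reactants: 6 (4R)-2,6,6-trimethyl-4-(triethylsilyloxy)cyclohex-1-en-1-yl trifluoromethanesulfonate; 17 (2E)-3-methylpent-2-en-4-yn-1-ol
Product: 18 (2E)-3-methyl-5-[(4R)-2,6,6-trimethyl-4-(triethylsilyloxy)cyclohex-1-en-1-yl]pent-2-en-4-yn-1-ol
Conditions: Pd(PPh3)4 (5 mol%), CuI (10 mol%), i-Pr2NH, DMF, 25 °C
Reagents that add atoms: none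
Why: Sonogashira coupling joins the vinyl triflate to the terminal alkyne (C6'–C7') with the E geometry of the enynol retained.

Step 13
Reactants: 18 (2E)-3-methyl-5-[(4R)-2,6,6-trimethyl-4-(triethylsilyloxy)cyclohex-1-en-1-yl]pent-2-en-4-yn-1-ol
Product: 19 triethyl{[(1R)-4-[(3E)-5-bromo-3-methylpent-3-en-1-yn-1-yl]-3,5,5-trimethylcyclohex-3-en-1-yl]oxy}silane
Conditions: CBr4, PPh3, CH2Cl2, 0 °C
Reagents that add atoms: carbon tetrabromide, BrC(Br)(Br)Br
Why: The Appel reaction converts the primary allylic alcohol to the bromide by SN2 displacement without allylic transposition.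

Step 14
Reactants: 19 triethyl{[(1R)-4-[(3E)-5-bromo-3-methylpent-3-en-1-yn-1-yl]-3,5,5-trimethylcyclohex-3-en-1-yl]oxy}silane
Product: 20 diethyl {(2E)-3-methyl-5-[(4R)-2,6,6-trimethyl-4-(triethylsilyloxy)cyclohex-1-en-1-yl]pent-2-en-4-yn-1-yl}phosphonate
Conditions: P(OEt)3 (neat), 100 °C
Reagents that add atoms: triethyl phosphite, CCOP(OCC)OCC
Why: Michaelis–Arbuzov reaction at the primary allylic carbon gives the C15 phosphonate.

Step 15
Reactants: 21 (2E,4E,6E)-2,7-dimethylocta-2,4,6-trienedial; 22 triethyl phosphonoacetate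
Product: 24 ethyl (2E,4E,6E,8E)-4,9-dimethyl-10-oxodeca-2,4,6,8-tetraenoate, via sodium phosphonoacetate carbanion 23 (not isolated)
Conditions: NaH, THF, 0 °C; then added to 21 (3 equiv), THF, −20 to 0 °C
Reagents that add atoms: none
Why: Horner–Wadsworth–Emmons olefination with a stabilised phosphonate is E-selective, and the threefold excess of the symmetrical dialdehyde holds it at mono-olefination.

Step 16
Reactants: 20 diethyl {(2E)-3-methyl-5-[(4R)-2,6,6-trimethyl-4-(triethylsilyloxy)cyclohex-1-en-1-yl]pent-2-en-4-yn-1-yl}phosphonate; 24 ethyl (2E,4E,6E,8E)-4,9-dimethyl-10-oxodeca-2,4,6,8-tetraenoate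
Product: 26 ethyl (2E,4E,6E,8E,10E,12E)-4,9,13-trimethyl-15-[(4R)-2,6,6-trimethyl-4-(triethylsilyloxy)cyclohex-1-en-1-yl]pentadeca-2,4,6,8,10,12-hexaen-14-ynoate, via sodium phosphonate carbanion 25 (not isolated)
Conditions: NaN(SiMe3)2, THF, −78 °C; then 24, −78 to 0 °C
Reagents that add atoms: none
Why: Horner–Wadsworth–Emmons olefination of the allylic phosphonate carbanion with the aldehyde forms C11'=C12' E-selectively, so no thermal isomerisation is needed that could scramble the 9'-geometry beside the alkyne.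

Step 17
Reactants: 26 ethyl (2E,4E,6E,8E,10E,12E)-4,9,13-trimethyl-15-[(4R)-2,6,6-trimethyl-4-(triethylsilyloxy)cyclohex-1-en-1-yl]pentadeca-2,4,6,8,10,12-hexaen-14-ynoate
Product: 27 (2E,4E,6E,8E,10E,12E)-4,9,13-trimethyl-15-[(4R)-2,6,6-trimethyl-4-(triethylsilyloxy)cyclohex-1-en-1-yl]pentadeca-2,4,6,8,10,12-hexaen-14-yn-1-ol
Conditions: i-Bu2AlH (DIBAL-H), CH2Cl2, −78 °C
Reagents that add atoms: none
Why: DIBAL-H 1,2-reduction of the conjugated ester gives the allylic alcohol.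

Step 18
Reactants: 27 (2E,4E,6E,8E,10E,12E)-4,9,13-trimethyl-15-[(4R)-2,6,6-trimethyl-4-(triethylsilyloxy)cyclohex-1-en-1-yl]pentadeca-2,4,6,8,10,12-hexaen-14-yn-1-ol
Product: 28 (2E,4E,6E,8E,10E,12E)-4,9,13-trimethyl-15-[(4R)-2,6,6-trimethyl-4-(triethylsilyloxy)cyclohex-1-en-1-yl]pentadeca-2,4,6,8,10,12-hexaen-14-ynal
Conditions: MnO2, CH2Cl2, 25 °C
Reagents that add atoms: none
Why: MnO2 allylic oxidation converts only the polyenylic primary alcohol to the aldehyde.

Step 19
Reactants: 28 (2E,4E,6E,8E,10E,12E)-4,9,13-trimethyl-15-[(4R)-2,6,6-trimethyl-4-(triethylsilyloxy)cyclohex-1-en-1-yl]pentadeca-2,4,6,8,10,12-hexaen-14-ynal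
Product: 29 (2E,4E,6E,8E,10E,12E)-15-[(4R)-4-hydroxy-2,6,6-trimethylcyclohex-1-en-1-yl]-4,9,13-trimethylpentadeca-2,4,6,8,10,12-hexaen-14-ynal
Conditions: Et3N·3HF, THF, 25 °C
Reagents that add atoms: none
Why: Fluoride-mediated desilylation frees the ring hydroxyl without affecting the polyenal.

Step 20
Reactants: 29 (2E,4E,6E,8E,10E,12E)-15-[(4R)-4-hydroxy-2,6,6-trimethylcyclohex-1-en-1-yl]-4,9,13-trimethylpentadeca-2,4,6,8,10,12-hexaen-14-ynal
Product: 30 (1R)-3,5,5-trimethyl-4-[(3E,5E,7E,9E,11E,13E)-3,7,12-trimethyl-15-oxopentadeca-3,5,7,9,11,13-hexaen-1-yn-1-yl]cyclohex-3-en-1-yl acetate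
Conditions: Ac2O, pyridine, DMAP (cat.), CH2Cl2, 0 to 25 °C
Reagents that add atoms: acetic anhydride, CC(=O)OC(C)=O
Why: DMAP-catalysed acylation installs the 3'-acetate of the target and completes fragment B.

Step 21
Reactants: 16 1-[(1S,4S,6R)-2,2,6-trimethyl-4-(triethylsilyloxy)-7-oxabicyclo[4.1.0]heptan-1-yl]butan-2-one; 30 (1R)-3,5,5-trimethyl-4-[(3E,5E,7E,9E,11E,13E)-3,7,12-trimethyl-15-oxopentadeca-3,5,7,9,11,13-hexaen-1-yn-1-yl]cyclohex-3-en-1-yl acetate
Product: 32 (1R)-4-[(3E,5E,7E,9E,11E,13E)-15-hydroxy-3,7,12,16-tetramethyl-17-oxo-18-[(1S,4S,6R)-2,2,6-trimethyl-4-(triethylsilyloxy)-7-oxabicyclo[4.1.0]heptan-1-yl]octadeca-3,5,7,9,11,13-hexaen-1-yn-1-yl]-3,5,5-trimethylcyclohex-3-en-1-yl acetate (mixture at C15 and C16 of the chain), via lithium enolate 31 (not isolated)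
Conditions: lithium diisopropylamide (LDA, 1.05 equiv), THF, −78 °C; then 30, −78 °C; AcOH, −78 °C
Reagents that add atoms: none
Why: Intermolecular aldol addition: LDA deprotonates kinetically at the C9 methylene (the C7 methylene is neopentyl-like beside the fully substituted oxirane carbon) and the enolate adds 1,2 to the aldehyde at −78 °C faster than it touches the acetate, the two new centres being removed in step 22.

Step 22
Reactants: 32 aldol adduct (name as in step 21)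
Product: 34 (1R)-3,5,5-trimethyl-4-[(3E,5E,7E,9E,11E,13E,15E)-3,7,12,16-tetramethyl-17-oxo-18-[(1S,4S,6R)-2,2,6-trimethyl-4-(triethylsilyloxy)-7-oxabicyclo[4.1.0]heptan-1-yl]octadeca-3,5,7,9,11,13,15-heptaen-1-yn-1-yl]cyclohex-3-en-1-yl acetate, via methanesulfonate 33 (not isolated)
Conditions: MsCl, Et3N, CH2Cl2, −20 to 25 °C
Reagents that add atoms: none
Why: Mesylation and in-situ E1cB elimination through the C9 enolate give the trisubstituted enone as the thermodynamically preferred 9E isomer, the amine being too weak a base to open the β,γ-epoxy ketone.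

Step 23
Reactants: 34 3-O-triethylsilyl ether of the target (name as in step 22)
Product: 35 (1R)-4-[(3E,5E,7E,9E,11E,13E,15E)-18-[(1S,4S,6R)-4-hydroxy-2,2,6-trimethyl-7-oxabicyclo[4.1.0]heptan-1-yl]-3,7,12,16-tetramethyl-17-oxooctadeca-3,5,7,9,11,13,15-heptaen-1-yn-1-yl]-3,5,5-trimethylcyclohex-3-en-1-yl acetate
Conditions: Et3N·3HF, THF, 0 to 25 °C
Reagents that add atoms: none
Why: Fluoride-mediated desilylation under nearly neutral conditions leaves the acetate, the oxirane, the base-labile epoxy ketone and the polyene untouched and gives the target.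

**Compound list**

1 | 2,6,6-trimethylcyclohex-2-ene-1,4-dione (ketoisophorone) | CC1=CC(=O)CC(C)(C)C1=O | starting material
2 | (4S)-4-hydroxy-2,6,6-trimethylcyclohex-2-en-1-one | O[C@@H]1C=C(C)C(=O)C(C)(C)C1 | intermediate
3 | (4R)-4-hydroxy-2,2,6-trimethylcyclohexan-1-one, C6 epimer mixture | O[C@@H]1CC(C)C(=O)C(C)(C)C1 | intermediate
4 | (4R)-2,2,6-trimethyl-4-(triethylsilyloxy)cyclohexan-1-one, C6 epimer mixture | CC[Si](CC)(CC)O[C@@H]1CC(C)C(=O)C(C)(C)C1 | intermediate
5 | lithium (4R)-2,6,6-trimethyl-4-(triethylsilyloxy)cyclohex-1-en-1-olate | CC[Si](CC)(CC)O[C@@H]1CC(C)=C([O-])C(C)(C)C1.[Li+] | intermediate (not isolated)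
6 | (4R)-2,6,6-trimethyl-4-(triethylsilyloxy)cyclohex-1-en-1-yl trifluoromethanesulfonate | CC[Si](CC)(CC)O[C@@H]1CC(C)=C(OS(=O)(=O)C(F)(F)F)C(C)(C)C1 | intermediate
7 | methyl (4R)-2,6,6-trimethyl-4-(triethylsilyloxy)cyclohex-1-ene-1-carboxylate | CC[Si](CC)(CC)O[C@@H]1CC(C)=C(C(=O)OC)C(C)(C)C1 | intermediate
8 | [(4R)-2,6,6-trimethyl-4-(triethylsilyloxy)cyclohex-1-en-1-yl]methanol | CC[Si](CC)(CC)O[C@@H]1CC(C)=C(CO)C(C)(C)C1 | intermediate
9 | [(1R,4S,6R)-2,2,6-trimethyl-4-(triethylsilyloxy)-7-oxabicyclo[4.1.0]heptan-1-yl]methanol (oxirane anti to OSi) | OC[C@@]12O[C@]1(C)C[C@@H](O[Si](CC)(CC)CC)CC2(C)C | intermediate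
10 | (1S,4S,6R)-2,2,6-trimethyl-4-(triethylsilyloxy)-7-oxabicyclo[4.1.0]heptane-1-carbaldehyde | O=C[C@@]12O[C@]1(C)C[C@@H](O[Si](CC)(CC)CC)CC2(C)C | intermediate
11 | propyltriphenylphosphonium bromide | CCC[P+](c1ccccc1)(c1ccccc1)c1ccccc1.[Br-] | starting material
12 | propylidenetriphenylphosphorane | CCC=P(c1ccccc1)(c1ccccc1)c1ccccc1 | intermediate (not isolated)
13 | triethyl{[(1S,4S,6R)-1-[(1Z)-but-1-en-1-yl]-2,2,6-trimethyl-7-oxabicyclo[4.1.0]heptan-4-yl]oxy}silane | CC/C=C\[C@@]12O[C@]1(C)C[C@@H](O[Si](CC)(CC)CC)CC2(C)C | intermediate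
14 | 9-{1-[(1S,4S,6R)-2,2,6-trimethyl-4-(triethylsilyloxy)-7-oxabicyclo[4.1.0]heptan-1-yl]butan-2-yl}-9-borabicyclo[3.3.1]nonane | CCC(C[C@@]12O[C@]1(C)C[C@@H](O[Si](CC)(CC)CC)CC2(C)C)B1C2CCCC1CCC2 | intermediate (not isolated)
15 | 1-[(1S,4S,6R)-2,2,6-trimethyl-4-(triethylsilyloxy)-7-oxabicyclo[4.1.0]heptan-1-yl]butan-2-ol, carbinol epimers | CCC(O)C[C@@]12O[C@]1(C)C[C@@H](O[Si](CC)(CC)CC)CC2(C)C | intermediate
16 | 1-[(1S,4S,6R)-2,2,6-trimethyl-4-(triethylsilyloxy)-7-oxabicyclo[4.1.0]heptan-1-yl]butan-2-one (fragment A) | CCC(=O)C[C@@]12O[C@]1(C)C[C@@H](O[Si](CC)(CC)CC)CC2(C)C | intermediate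
17 | (2E)-3-methylpent-2-en-4-yn-1-ol | C#C/C(C)=C/CO | starting material
18 | (2E)-3-methyl-5-[(4R)-2,6,6-trimethyl-4-(triethylsilyloxy)cyclohex-1-en-1-yl]pent-2-en-4-yn-1-ol | CC[Si](CC)(CC)O[C@@H]1CC(C)=C(C#C/C(C)=C/CO)C(C)(C)C1 | intermediate
19 | triethyl{[(1R)-4-[(3E)-5-bromo-3-methylpent-3-en-1-yn-1-yl]-3,5,5-trimethylcyclohex-3-en-1-yl]oxy}silane | CC[Si](CC)(CC)O[C@@H]1CC(C)=C(C#C/C(C)=C/CBr)C(C)(C)C1 | intermediate
20 | diethyl {(2E)-3-methyl-5-[(4R)-2,6,6-trimethyl-4-(triethylsilyloxy)cyclohex-1-en-1-yl]pent-2-en-4-yn-1-yl}phosphonate | CC[Si](CC)(CC)O[C@@H]1CC(C)=C(C#C/C(C)=C/CP(=O)(OCC)OCC)C(C)(C)C1 | intermediate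
21 | (2E,4E,6E)-2,7-dimethylocta-2,4,6-trienedial | O=C/C(C)=C/C=C/C=C(\C)C=O | starting material
22 | triethyl phosphonoacetate | CCOC(=O)CP(=O)(OCC)OCC | starting material
23 | sodium salt of the triethyl phosphonoacetate carbanion | [Na+].CCOC(=O)[CH-]P(=O)(OCC)OCC | intermediate (not isolated)
24 | ethyl (2E,4E,6E,8E)-4,9-dimethyl-10-oxodeca-2,4,6,8-tetraenoate | CCOC(=O)/C=C/C(C)=C/C=C/C=C(\C)C=O | intermediate
25 | sodium salt of the α-carbanion of phosphonate 20 | [Na+].CC[Si](CC)(CC)O[C@@H]1CC(C)=C(C#C/C(C)=C/[CH-]P(=O)(OCC)OCC)C(C)(C)C1 | intermediate (not isolated)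
26 | ethyl (2E,4E,6E,8E,10E,12E)-4,9,13-trimethyl-15-[(4R)-2,6,6-trimethyl-4-(triethylsilyloxy)cyclohex-1-en-1-yl]pentadeca-2,4,6,8,10,12-hexaen-14-ynoate | CC[Si](CC)(CC)O[C@@H]1CC(C)=C(C#C/C(C)=C/C=C/C(C)=C/C=C/C=C(C)/C=C/C(=O)OCC)C(C)(C)C1 | intermediate
27 | corresponding all-E hexaenynol (C1 alcohol of 26) | CC[Si](CC)(CC)O[C@@H]1CC(C)=C(C#C/C(C)=C/C=C/C(C)=C/C=C/C=C(C)/C=C/CO)C(C)(C)C1 | intermediate
28 | corresponding all-E hexaenynal (C1 aldehyde of 27) | CC[Si](CC)(CC)O[C@@H]1CC(C)=C(C#C/C(C)=C/C=C/C(C)=C/C=C/C=C(C)/C=C/C=O)C(C)(C)C1 | intermediate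
29 | (2E,4E,6E,8E,10E,12E)-15-[(4R)-4-hydroxy-2,6,6-trimethylcyclohex-1-en-1-yl]-4,9,13-trimethylpentadeca-2,4,6,8,10,12-hexaen-14-ynal | O[C@@H]1CC(C)=C(C#C/C(C)=C/C=C/C(C)=C/C=C/C=C(C)/C=C/C=O)C(C)(C)C1 | intermediate
30 | (1R)-3,5,5-trimethyl-4-[(3E,5E,7E,9E,11E,13E)-3,7,12-trimethyl-15-oxopentadeca-3,5,7,9,11,13-hexaen-1-yn-1-yl]cyclohex-3-en-1-yl acetate (fragment B) | CC(=O)O[C@@H]1CC(C)=C(C#C/C(C)=C/C=C/C(C)=C/C=C/C=C(C)/C=C/C=O)C(C)(C)C1 | intermediate
31 | lithium enolate of 16 at C9 (but-2-en-2-olate, E/Z mixture) | [Li+].CC=C([O-])C[C@@]12O[C@]1(C)C[C@@H](O[Si](CC)(CC)CC)CC2(C)C | intermediate (not isolated)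
32 | aldol adduct: 10-hydroxy-9,10-dihydro derivative of 34 (carotenoid numbering), mixture at C9 and C10 | CC(=O)O[C@@H]1CC(C)=C(C#C/C(C)=C/C=C/C(C)=C/C=C/C=C(C)/C=C/C(O)C(C)C(=O)C[C@@]23O[C@]2(C)C[C@@H](O[Si](CC)(CC)CC)CC3(C)C)C(C)(C)C1 | intermediate
33 | 10-methanesulfonate of 32 | CC(=O)O[C@@H]1CC(C)=C(C#C/C(C)=C/C=C/C(C)=C/C=C/C=C(C)/C=C/C(OS(C)(=O)=O)C(C)C(=O)C[C@@]23O[C@]2(C)C[C@@H](O[Si](CC)(CC)CC)CC3(C)C)C(C)(C)C1 | intermediate (not isolated)
34 | 3-O-triethylsilyl ether of the target (full name in step 22) | CC(=O)O[C@@H]1CC(C)=C(C#C/C(C)=C/C=C/C(C)=C/C=C/C=C(C)/C=C/C=C(\C)C(=O)C[C@@]23O[C@]2(C)C[C@@H](O[Si](CC)(CC)CC)CC3(C)C)C(C)(C)C1 | intermediate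
35 | (3S,5R,6S,3'R)-3'-acetoxy-5,6-epoxy-3-hydroxy-7',8'-didehydro-5,6,7,8-tetrahydro-β,β-caroten-8-one (full name in step 23) | CC(=O)O[C@@H]1CC(C)=C(C#C/C(C)=C/C=C/C(C)=C/C=C/C=C(C)/C=C/C=C(\C)C(=O)C[C@@]23O[C@]2(C)C[C@@H](O)CC3(C)C)C(C)(C)C1 | target

**Count and risks**

Total: 23 steps. Longest linear sequence: 15 steps (1–4, 12–14, 16–23, from ketoisophorone).

Step 10 (hydroboration of the alkenyl oxirane). The risk is borane-induced opening of the allylic epoxide or slow addition to the hindered alkene. The fallback sets out from 10 and comes back at 16. A boron-Wittig reaction of 10 with 1,1-bis(pinacolboryl)propane and lithium 2,2,6,6-tetramethylpiperidide (THF, −78 to 0 °C) gives the alkenyl boronate F1, whose boron already sits on C8. Oxidation with NaBO3·4H2O in THF/water converts the C–B bond to the enol and so directly to ketone 16, and no borane hydride ever meets the alkenyl oxirane.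

Step 21 (aldol addition). The risk is the strongly basic lithium enolate: any deprotonation at C7 opens the oxirane, and proton transfer or attack on the acetate competes if addition to the large polyenal is slow. The fallback sets out from 16 and comes back at 32. The kinetic enolate is trapped with Me3SiCl as the trimethylsilyl enol ether F2, whose regiochemistry can be checked and purified on a simple compound. NBS in THF at −78 °C then gives the 3-bromo ketone F3. A Reformatsky-type addition with CrCl2 and catalytic LiI (THF, 20 °C) in the presence of 30 generates a non-basic chromium enolate regiospecifically at C9 and gives 32.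

Step 22 (dehydration). The risk is that the sulfonate of the polyenyl carbinol ionises, giving chloride capture or Z/E mixtures, or that the base opens the epoxy ketone. The fallback sets out from 16, by way of the bromo ketone F3 described above, and comes back at 34, by-passing 32. F3 and PPh3 (toluene, 60 °C) give the phosphonium bromide F4, and aqueous Na2CO3 gives the acyl-stabilised ylide F5. Wittig olefination of 30 with F5 (toluene, 80 °C) forms C9=C10 directly as the E-enone under neutral conditions.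

**Further compounds**

F1 | step 10 | 4,4,5,5-tetramethyl-2-{1-[(1S,4S,6R)-2,2,6-trimethyl-4-(triethylsilyloxy)-7-oxabicyclo[4.1.0]heptan-1-yl]but-1-en-2-yl}-1,3,2-dioxaborolane (E/Z mixture) | CCC(B1OC(C)(C)C(C)(C)O1)=C[C@@]12O[C@]1(C)C[C@@H](O[Si](CC)(CC)CC)CC2(C)C
F2 | step 21 | triethyl{[(1S,4S,6R)-2,2,6-trimethyl-1-[2-(trimethylsilyloxy)but-2-en-1-yl]-7-oxabicyclo[4.1.0]heptan-4-yl]oxy}silane (E/Z mixture) | CC=C(O[Si](C)(C)C)C[C@@]12O[C@]1(C)C[C@@H](O[Si](CC)(CC)CC)CC2(C)C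
F3 | step 21 | 3-bromo-1-[(1S,4S,6R)-2,2,6-trimethyl-4-(triethylsilyloxy)-7-oxabicyclo[4.1.0]heptan-1-yl]butan-2-one (epimers at C3) | CC(Br)C(=O)C[C@@]12O[C@]1(C)C[C@@H](O[Si](CC)(CC)CC)CC2(C)C
F4 | step 22 | {3-oxo-4-[(1S,4S,6R)-2,2,6-trimethyl-4-(triethylsilyloxy)-7-oxabicyclo[4.1.0]heptan-1-yl]butan-2-yl}triphenylphosphonium bromide | CC(C(=O)C[C@@]12O[C@]1(C)C[C@@H](O[Si](CC)(CC)CC)CC2(C)C)[P+](c1ccccc1)(c1ccccc1)c1ccccc1.[Br-]
F5 | step 22 | 1-[(1S,4S,6R)-2,2,6-trimethyl-4-(triethylsilyloxy)-7-oxabicyclo[4.1.0]heptan-1-yl]-3-(triphenylphosphoranylidene)butan-2-one | CC(C(=O)C[C@@]12O[C@]1(C)C[C@@H](O[Si](CC)(CC)CC)CC2(C)C)=P(c1ccccc1)(c1ccccc1)c1ccccc1
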